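The runs are calculated for substances that don't exist; noise was put on by code.

Start from Sunday's fall.

| flask | starting material | reagent | second substrate | remark | time |
|---|---|---|---|---|---|
| Tuesday's | 1.2 M | 0.80 equiv (fed, over 3.0 h) | 0.50 equiv | the very flask that is asked about, followed so far; the fed solution adds 0.20 times the starting volume |  |
| Sunday's | 1.2 M | 0.80 equiv (fed, over 3.0 h) | 0.75 equiv | run made earlier; the fed solution adds 0.20 times the starting volume |  |
| flask | 1.2 M | 0.800 equiv (fed, over 3.0 h) | 0.500 equiv | the fed solution adds 0.20 times the starting volume | 2.0 d |

- Tuesday's (time / h: target / %): 1.00: 4; 2.00: 11; 3.00: 18; 4.00: 23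
- Sunday's (time / h: target / %): 5.00: 23; 10.0: 16; 15.0: 15; 20.0: 14

(readings scatter by 1.5 percentage points)

- the best time, 2.0 d at the latest, for target
- the amount of target, in percent of the starting material charged, at that time

- every charge counts on the volume at the start, and the solution that is fed holds the whole dose
- the numbers in the tables scatter with a standard deviation of 1.5 percentage points

Two views of Tuesday's flask part over that fall. The first, which became the forecast, blames the second substrate and holds that “the long-time target is roughly reagent minus second substrate”, so it gives 29% at 2 d, the end of the window.

The second view, my own, lets target leave by a first-order loss of its own, whatever the second substrate does, and takes the gain as pseudo-first-order, proportional to the reagent concentration. Tuesday's flask gains 0.0700 h⁻¹ of the charge between 2.00 h and 3.00 h. Sunday's excess over its last reading shrinks from 9 points to 2 points between 5.00 h and 10.0 h, which makes a loss constant of 0.301 h⁻¹, a rough reading with a scatter of 1.5 points on each number.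

Gain over loss gives 23.3%, the balance height, the amount of target at which loss per hour equals gain per hour. So I expect Tuesday's flask to stop rising near that height, close to Sunday's 5.00 h, whereas the forecast runs on to the end of the window and stands 5.7 points higher.

The simulation gives 21.0% at 0.187 d.

    starting material + reagent ⇌ target (K = 2.31 L mol⁻¹, k = 1.05 × 10⁻⁴ L mol⁻¹ s⁻¹)
    second substrate + reagent ⇌ second product (K = 1.90 L mol⁻¹, k = 2.20 × 10⁻⁴ L mol⁻¹ s⁻¹)
    target ⇌ isomer of the product (K = 4.46, k = 9.00 × 10⁻⁵ s⁻¹)
    2 second substrate → homo dimer (k = 3.43 × 10⁻⁴ L mol⁻¹ s⁻¹)

Tuesday's flask peaks 2.3 points below the balance height, and at 2.00 d it holds 11.9% of target beside 52.9% of isomer of the product. The first view's rising target holds in Tuesday's flask up to the best time, with target at 17.6% at 0.125 d and at 21.0% at 0.187 d. The neighbour flask charged with 0.200 equiv of reagent has a quarter of the recipe's reagent, so the same reckoning scales the gain, keeps the loss and gives a balance height of 5.82%; that neighbour peaks at 6.09%.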